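South-east, with 2.00 times the catalyst charge of south-west, reads 2.32 times south-west's target at 2.50 h, taking the mean of its own readings at 2.00 h and 3.00 h, more than the charge ratio.

the same everywhere: impurity 13 mM
- south-west: substrate 0.22 M; reagent 0.286 M; free catalyst 40 mM; run made earlier
- south-east: substrate 0.22 M; reagent 0.286 M; free catalyst 80 mM; run made earlier
- elm: substrate 0.22 M (in portions, 4, over 2.0 h); reagent 0.286 M; free catalyst 40 mM; first portion at the start, last at 2.0 h; time 10 h
- oak: substrate 0.22 M (fed, over 2.0 h); reagent 0.286 M; free catalyst 40 mM; all else is in the flask from the start; the feed brings no volume worth counting; time 10 h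
- ash: substrate 0.22 M; reagent 0.286 M; free catalyst 40 mM; everything together at the start; time 10 h
- maple: substrate 0.22 M; reagent 0.286 M (fed, over 2.0 h); free catalyst 40 mM; all else is in the flask from the start; the feed brings no volume worth counting; time 10 h

- south-west (time / h: target / %): 2.50: 3.9; 5.00: 5.9; 8.00: 7.9; 10.0: 8.1
- south-east (time / h: target / %): 0.417: 1.0; 1.00: 4.0; 2.00: 7.6; 3.00: 10.5

(readings scatter by 0.3 percentage points)

- the best flask by amount of target, in percent of the substrate charged; "all alike" if 1.5 percentage points covers them all (elm / oak / ash / maple / all alike)
- amount of target at the end, in percent of the substrate charged, elm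
- amount of target at the end, in percent of the substrate charged, oak
- amount of target at the end, in percent of the substrate charged, ash
- amount of target at the end, in percent of the substrate charged, maple

- steps thought possible: reagent + free catalyst <-> catalyst intermediate A; substrate + catalyst intermediate A -> catalyst intermediate B; catalyst intermediate B -> free catalyst + target; 2 reagent -> self-condensation product; free catalyst + impurity -> spent catalyst

We carry one quantity: the working catalyst w, which is c(free catalyst) at the charge less c(impurity) at the charge, 27.0 mM in south-west. Impurity is the limiting reagent of the poisoning step, since its charge is smaller than the catalyst's, and each impurity takes one catalyst. South-east has 67.0 mM, a ratio of 2.48 against the 2.32 read. Elm, oak, ash and maple share this w and the reagent charge, so we put each near south-west's 8.1 % and answer all alike. That is our bet that the manner of addition matters little, and the runs do not test it.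

The forecast differs: elm 6.5 %, oak 6.4 %, ash 8.2 %, maple 8.5 %, best maple, on the ground that “Dosing substrate wastes the early reagent-rich period”.

The flasks give elm 7.83 %, oak 7.75 %, ash 7.97 % and maple 8.32 %. The spread of 0.57 percentage points is less than the margin, so the answer is all alike.

    reagent + free catalyst ⇌ catalyst intermediate A (K = 1.30 L mol⁻¹, k = 2.90 × 10⁻⁴ L mol⁻¹ s⁻¹)
    substrate + catalyst intermediate A → catalyst intermediate B (k = 0.0560 L mol⁻¹ s⁻¹)
    catalyst intermediate B → free catalyst + target (k = 8.90 × 10⁻⁴ s⁻¹)
    2 reagent → self-condensation product (k = 5.10 × 10⁻⁴ L mol⁻¹ s⁻¹)
    free catalyst + impurity → spent catalyst (k = 0.0310 L mol⁻¹ s⁻¹)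

At 10.0 h ash holds free catalyst at 67.0 % of its charge, and with both intermediates counted that makes 27.0 mM against w of 27.0 mM. A neighbour flask is maple with free catalyst at 16.0 mM, so its w is 3.00 mM, and scaling maple's target by w gives 0.924 %. The neighbour gives 1.53 %, more than that. At 10.0 h its free catalyst stands at 19.2 % of the charge, 3.07 mM, and its spent catalyst at 80.6 %.

All runs are calculated from invented constants; scatter was added.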